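## Analysis of the target

Entonaemin A (23) is a 6,7-dihydro-1H-isochromen-8(5H)-one. Ring A is the carbocycle C4a–C5–C6–C7–C8–C8a and ring B the 1H-pyran C1–O2–C3–C4–C4a–C8a; they share the C4a=C8a double bond, and C3 carries an (E)-3-hydroxyprop-1-enyl chain (C9 to C11). Ring A holds the C8 ketone, the tertiary carbinol C7 with its methyl group, the carbinol C6 (esterified with orsellinic acid) and the C5 methylene. C6 and C7 are the only stereocentres; both are R and their oxygen atoms are cis on ring A. The sensitive groups are these: the array O2–C3=C4–C4a=C8a–C8=O is a doubly vinylogous ester that aqueous acid can hydrate; the C5 hydrogens are vinylogously acidic, so base can expel the C6 acyloxy group (E1cB); the tertiary α-ketol at C7/C8 can undergo an acyloin shift; and the resorcinol and the allylic alcohol are free. The hard parts are the vicinal tertiary/secondary diol of fixed configuration beside a ketone, telling C8 from C4a when ring B is attached, and placing a 2,6-disubstituted benzoate on a hindered secondary hydroxyl late in the route. The plan rests on one observation: C8 (carbonyl), C7 (methyl carbinol), C6 (carbinol) and C5 (methylene) repeat C1 to C4 of 2-C-methyl-D-erythrono-1,4-lactone (1) with the same (R,R) cis-diol, so ring A can be closed onto the old lactone carbon C8 from a two-carbon ketone unit (C4a, C8a) attached at C5.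

## Retrosynthetic reasoning

Target numbering is used for all intermediates. In keto ester 7 the ester carbon is C8, the ring carbons of the dioxolane are C7 and C6, the methylene is C5, the ketone carbon is C4a and the ketone methyl is C8a.

O–Si bonds. The target 23 is traced back to its tris-silyl ether 22. The phenols and the C11 hydroxyl must be masked while the ester is made, and silyl ethers leave together under buffered fluoride, which spares both the dienol ether and the base-labile β-acyloxy arrangement.

C6–O acyl bond. 22 is cut at the ester into diol 18 and acid chloride 21. Only the secondary C6 hydroxyl can be acylated; the tertiary C7 hydroxyl is too hindered, so no further protection is needed. 21 is made from orsellinic acid 19 through the persilylated compound 20, whose silyl ester can be turned into the acid chloride without releasing free strong acid.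

Ketal C–O bonds. 18 comes from ketal 17. The isopropylidene group is kept until here because it masks both hydroxyls through every basic and organometallic step and, as a cis-fused ring, holds the reacting groups together in the key step.

O2–C3 bond. Ring B of 17 is opened to the hydroxymethyl enynone 16. In the forward direction the C1 hydroxyl adds to C3, the δ-carbon of the ynenone, in a 6-endo closure that is matched electronically. 16 comes from aldehyde 15 by 1,2-reduction.

C4a–C4 bond. 15 is cut between C4a and the alkyne into chloro aldehyde 12 and the silylated enyne 14 (from enynol 13). The C4a–Cl bond of 12 is a vinylogous acid chloride activated by two carbonyl groups, which makes the cross-coupling easy and brings the C3/C4 unit and the whole side chain in one piece.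

C8a–C1 bond and C4a–Cl bond. 12 goes back through enaminone 10 to dione 9. C1 is attached first, by condensing a formamide acetal with the C8a methylene between the two carbonyls; only then is the C4a oxygen exchanged for chlorine. A chloroiminium reagent applied directly to 9 would exchange oxygen for chlorine first and leave a β-chloro enone that is no longer nucleophilic at C8a. C8 is shielded by the quaternary, oxygen-bearing C7, which directs the exchange to C4a.

C8–C8a bond (key disconnection). Dione 9 is opened between C8 and C8a to keto ester 7. Cutting here and not at C4a–C5 or C7–C8 leaves both stereocentres in a fragment that is a sugar lactone, and the forward reaction is an intramolecular Claisen condensation in which an enolate attacks an ester, the natural polarity. It has to enolise the methyl group (C8a) and not C5.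

C5–C4a bond. 7 comes from alkene 6 by ozonolysis, and 6 from triflate 5 by copper-mediated transfer of a 2-propenyl group. The 2-propenyl group is an acetyl anion equivalent that tolerates the ester; a lithiated thioacetal would attack the ester. 5 is the triflate of hydroxy ester 4.

C8–O lactone bond. 4 is the ring-opened methyl ester of ketal lactone 2, which is the isopropylidene derivative of 1. The opening is done by saponification and O-methylation of the carboxylate, because a silyl iodide, the usual reagent for turning lactones into iodo esters, would cleave the ketal.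

## Alternatives that were turned down

Alternative 1: ring A by a Heck reaction, ring B by a following oxa-6π closure.
- Disconnection: C4a–C8a and O2–C1, leading back to the open-chain (Z)-vinyl iodide A1, which already carries the silylated orsellinate at C6, the C7 carbinol and a vinyl ketone (C8, C8a, C1).
- Forward key step: with Pd(OAc)2, PPh3 and Ag2CO3, zerovalent palladium formed in the flask inserts into the C4a–I bond and C4a adds to C8a of the vinyl ketone (6-exo-trig). β-Hydride loss from C8a leaves the exocyclic C8a=C1 double bond, and the O=C3–C4=C4a–C8a=C1 array closes by oxa-6π electrocyclisation to A2, the tris-silyl ether of the target.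
- For: both rings form in one operation from a fully functionalised chain; it is the most convergent plan; no ketal and therefore no late acid; C8 never has to be told from C4a.
- Against: the new bond must go to the α-carbon (C8a) of an enone, whereas carbopalladation of electron-poor alkenes prefers the β-carbon (C1), so 7-endo closure is a real competitor. A1 is an unprotected α′-hydroxy vinyl ketone, prone to polymerisation and conjugate addition. Both stereocentres must first be made in an acyclic chain by an asymmetric step, and every valuable fragment is already attached when the riskiest bond is formed.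
- Comparison: alternative 1 is stronger on convergence and on protecting-group operations. The chosen route offers a ring closure of matched polarity, stereocentres that are bought and not made, and a key step whose failure would cost only cheap material.

Alternative 2: ring A by zinc-chelated α-ketol ring enlargement of a cyclopentenol.
- Disconnection: C6–C7. Ring A is traced back to the cyclopentenol A3, in which C8 carries the hydroxyl (cis to the C6 ester) and an acetyl group (the future C7 and its methyl) and is bonded to C6.
- Forward key step: Zn(OTf)2 (divalent zinc) binds the C8 hydroxyl and the acetyl oxygen in a five-membered chelate, and C6 shifts from C8 to the acetyl carbon. The cyclopentene of A3 is thereby enlarged to ring A and the product is the ketol A4, which has the C8 ketone beside the new C7 carbinol. The chelate passes the configuration of C8 on to C7.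
- For: an atom-economic isomerisation that sets the quaternary carbinol stereospecifically; it is driven by ring enlargement and by conjugation of the new C8 ketone with C4a=C8a. Only one ketone is ever formed, so the C8/C4a problem does not arise; on this point it is stronger than the chosen route.
- Against: two groups can migrate from C8. C6 bears the electron-withdrawing acyloxy group and is a poorer migrating group than the alkenyl carbon C8a, whose shift gives the wrong skeleton in place of A4. The tertiary allylic C8 hydroxyl may ionise under the Lewis acid, and the ester may move to the cis C8 hydroxyl. A3, a fully substituted cyclopentene with two stereocentres, needs its own long asymmetric synthesis, and ring B still has to be closed from A4 afterwards.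
- Comparison: more steps to the key intermediate and a migration whose direction the substrate does not secure. In the chosen route the enolate has only one six-membered closure open to it.

Alternative 3: building the resorcylate arene on the C6 oxygen from an acylketene.
- Disconnection: inside the ester, at the C6–O acyl bond and the C1–C6 bond of the arene, leading to diol A5 (rings A and B complete, C11 silylated) and the diketo-dioxinone A6.
- Forward key step: heating A6 with A5 unmasks a ketene function that the C6 hydroxyl captures. NEt3 in the same flask folds the resulting 3,5,7-trioxooctanoate chain by aldol condensation and dehydration into the resorcylate ring of A7, the C11 silyl ether of the target.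
- For: the acylating carbon is small and very electrophilic, so the hindered hydroxyl is acylated without an activating base; no phenol protecting groups; only one silyl ether is left to cleave. On the esterification itself this is stronger than the acid chloride used in step 15.
- Against: it is an endgame and does not touch the real problem, the ring A/ring B core with its two stereocentres. Heating near 100 °C and amine-promoted cyclisation act on a substrate with a base-labile β-acyloxy arrangement and an α-ketol, and O-cyclisation of the keto-ester chain competes with the C-cyclisation that gives the arene.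
- Comparison: as a key step it forms one ring and no stereocentre of the core. The chosen strategy supplies the core and both stereocentres; alternative 3 is kept as the fallback for step 15.

Key step: step 6

Assumption: lactone 1 and acid 19 are bought as such, and enynol 13 is bought or purified as the single E isomer.

Step 1
Reactants: 1 2-C-methyl-D-erythrono-1,4-lactone
Product: 2 2,3-O-isopropylidene-2-C-methyl-D-erythrono-1,4-lactone
Conditions: Me2C(OMe)2, TsOH·H2O (cat.), acetone, rt
Reagents that add atoms: 2,2-dimethoxypropane, COC(C)(C)OC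
Why: Acid-catalysed ketal exchange (acetonide formation) on the cis-1,2-diol should give the cis-fused dioxolane; no stereocentre is touched.

Step 2
Reactants: 2 2,3-O-isopropylidene-2-C-methyl-D-erythrono-1,4-lactone
Product: 4 methyl (2R,3R)-4-hydroxy-2,3-(isopropylidenedioxy)-2-methylbutanoate, via potassium carboxylate 3 (not isolated)
Conditions: KOH (1.0 equiv), MeOH/H2O, 0 °C → rt; evaporate; MeI, DMF, 0 °C → rt; cold neutral work-up, used at once
Reagents that add atoms: KOH, [K+].[OH-]; iodomethane, CI
Why: Saponification opens the lactone at the acyl carbon, and the carboxylate is O-methylated by SN2 on iodomethane without acid or strong base. Exactly one equivalent of hydroxide and a cold work-up should hold back re-closure of 4 to 2.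

Step 3
Reactants: 4 methyl (2R,3R)-4-hydroxy-2,3-(isopropylidenedioxy)-2-methylbutanoate
Product: 5 methyl (2R,3R)-2,3-(isopropylidenedioxy)-2-methyl-4-(trifluoromethylsulfonyloxy)butanoate
Conditions: Tf2O, 2,6-lutidine, CH2Cl2, −78 °C; cold work-up, used at once
Reagents that add atoms: trifluoromethanesulfonic anhydride, O=S(=O)(OS(=O)(=O)C(F)(F)F)C(F)(F)F
Why: O-Sulfonylation of the primary alcohol at −78 °C is faster than lactonisation and turns C5 into a strong SN2 electrophile.

Step 4
Reactants: 5 methyl (2R,3R)-2,3-(isopropylidenedioxy)-2-methyl-4-(trifluoromethylsulfonyloxy)butanoate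
Product: 6 methyl (2R,3R)-2,3-(isopropylidenedioxy)-2,5-dimethylhex-5-enoate
Conditions: [CH2=C(CH3)]2CuMgBr (from CH2=C(CH3)MgBr and CuBr·SMe2), THF, −78 → −30 °C
Reagents that add atoms: isopropenylmagnesium bromide, CC(=C)[Mg]Br
Why: SN2 displacement of a primary triflate by an alkenyl homocuprate (copper-mediated sp3–sp2 coupling) forms the C5–C4a bond. The cuprate should not add to the hindered ester at low temperature, and the 2-propenyl group is a masked acetyl group.

Step 5
Reactants: 6 methyl (2R,3R)-2,3-(isopropylidenedioxy)-2,5-dimethylhex-5-enoate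
Product: 7 methyl (2R,3R)-2,3-(isopropylidenedioxy)-2-methyl-5-oxohexanoate
Conditions: O3, CH2Cl2, −78 °C; then PPh3, −78 °C → rt
Reagents that add atoms: ozone, [O-][O+]=O
Why: Ozonolysis of the 1,1-disubstituted alkene with reductive work-up should give the methyl ketone and formaldehyde. The neutral conditions leave ester and ketal alone and give no chance for β-elimination of the C6 oxygen.

Step 6
Reactants: 7 methyl (2R,3R)-2,3-(isopropylidenedioxy)-2-methyl-5-oxohexanoate
Product: 9 (3aR,7aR)-2,2,3a-trimethyltetrahydro-1,3-benzodioxole-4,6-dione, via lithium enolate 8 (not isolated)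
Conditions: LiN(SiMe3)2 (2.5 equiv), THF, slow addition of 7 at −78 °C, then → 0 °C; AcOH quench at −20 °C
Reagents that add atoms: none
Why: Slow addition of 7 to excess LiN(SiMe3)2 at −78 °C should remove a proton from the methyl group (C8a), the less hindered α-position, to give lithium enolate 8. On warming, the enolate carbon adds to the ester carbonyl (C8), methoxide leaves, and the second equivalent of base deprotonates the 1,3-dione at once, which makes the sequence irreversible; this is an intramolecular Claisen (Dieckmann-type) condensation of a δ-keto ester, the classical way to cyclohexane-1,3-diones. Ring A closes in the 6-(enolendo)-exo-trig mode. No stereocentre is formed: C6 and C7 come unchanged from lactone 1, and neither can epimerise, since C7 has no hydrogen and C6 is not α to a carbonyl group. The ester and the ketone side chain are cis on the dioxolane, so the reacting carbons are held close and the product is the cis-fused bicycle. The selectivity needed is enolisation toward C8a and not toward C5, whose enolate could expel the C6 oxygen (E1cB); the C5 position is the more hindered one, its enolate has no six-membered closure open to it, and any of it that forms can return to 8 by proton transfer while the condensation drains 8. The acetic acid quench should keep the ketal intact and give 9, largely as its enol.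

Step 7
Reactants: 9 (3aR,7aR)-2,2,3a-trimethyltetrahydro-1,3-benzodioxole-4,6-dione
Product: 10 (3aR,7aR)-5-[(dimethylamino)methylidene]-2,2,3a-trimethyltetrahydro-1,3-benzodioxole-4,6-dione
Conditions: Me2NCH(OMe)2, toluene, rt
Reagents that add atoms: N,N-dimethylformamide dimethyl acetal, COC(OC)N(C)C
Why: Aminomethylenation of the active methylene C8a by a formamide acetal should bring in C1 at the aldehyde oxidation level. No base is added, so the β-alkoxy ketone is not endangered.

Step 8
Reactants: 10 (3aR,7aR)-5-[(dimethylamino)methylidene]-2,2,3a-trimethyltetrahydro-1,3-benzodioxole-4,6-dione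
Product: 12 (3aR,7aR)-6-chloro-2,2,3a-trimethyl-4-oxo-3a,4,7,7a-tetrahydro-1,3-benzodioxole-5-carbaldehyde, via iminium chloride 11 (not isolated)
Conditions: (COCl)2, CH2Cl2, −20 → 0 °C; then aq. NaOAc, 0 °C
Reagents that add atoms: oxalyl chloride, O=C(Cl)C(Cl)=O; water, O
Why: Oxalyl chloride acylates a carbonyl oxygen of the vinylogous amide, chloride adds to the ring carbon and CO2, CO and chloride leave (chlorodeoxygenation, the second stage of a Vilsmeier haloformylation); buffered hydrolysis of 11 then frees the aldehyde. The C4a oxygen should react because C8 is flanked by the quaternary, oxygen-bearing C7, which lowers its basicity and blocks chloride attack.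

Step 9
Reactants: 13 (E)-pent-2-en-4-yn-1-ol
Product: 14 (E)-tert-butyl(pent-2-en-4-ynyloxy)diphenylsilane
Conditions: t-BuPh2SiCl, imidazole, CH2Cl2, 0 °C → rt
Reagents that add atoms: tert-butyl(chloro)diphenylsilane, CC(C)(C)[Si](Cl)(c1ccccc1)c1ccccc1
Why: Silylation of the primary allylic alcohol; the tert-butyldiphenylsilyl ether is chosen because it should outlast the aqueous acid of step 13.

Step 10
Reactants: 12 (3aR,7aR)-6-chloro-2,2,3a-trimethyl-4-oxo-3a,4,7,7a-tetrahydro-1,3-benzodioxole-5-carbaldehyde; 14 (E)-tert-butyl(pent-2-en-4-ynyloxy)diphenylsilane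
Product: 15 (3aR,7aR)-6-[(E)-5-(tert-butyldiphenylsilyloxy)pent-3-en-1-ynyl]-2,2,3a-trimethyl-4-oxo-3a,4,7,7a-tetrahydro-1,3-benzodioxole-5-carbaldehyde
Conditions: PdCl2(PPh3)2 (5 mol %), CuI (10 mol %), NEt3, THF, rt
Reagents that add atoms: none
Why: Sonogashira coupling forms the C4a–C4 bond. Zerovalent palladium, formed from the divalent precatalyst, inserts readily into the C4a–Cl bond, which is a vinylogous acid chloride activated by the aldehyde and the ketone; the E double bond of 14 is not involved.

Step 11
Reactants: 15 (3aR,7aR)-6-[(E)-5-(tert-butyldiphenylsilyloxy)pent-3-en-1-ynyl]-2,2,3a-trimethyl-4-oxo-3a,4,7,7a-tetrahydro-1,3-benzodioxole-5-carbaldehyde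
Product: 16 (3aR,7aR)-6-[(E)-5-(tert-butyldiphenylsilyloxy)pent-3-en-1-ynyl]-5-(hydroxymethyl)-2,2,3a-trimethyl-7,7a-dihydro-1,3-benzodioxol-4(3aH)-one
Conditions: NaBH4, CeCl3·7H2O, MeOH/THF, −78 °C
Reagents that add atoms: none
Why: Luche reduction: the CeCl3-modified borohydride should deliver hydride 1,2 to the aldehyde, much faster than to the hindered C8 ketone beside the quaternary C7, and the hard reagent should avoid conjugate reduction of the doubly activated C4a=C8a bond.

Step 12
Reactants: 16 (3aR,7aR)-6-[(E)-5-(tert-butyldiphenylsilyloxy)pent-3-en-1-ynyl]-5-(hydroxymethyl)-2,2,3a-trimethyl-7,7a-dihydro-1,3-benzodioxol-4(3aH)-one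
Product: 17 (6R,7R)-3-[(E)-3-(tert-butyldiphenylsilyloxy)prop-1-enyl]-6,7-(isopropylidenedioxy)-7-methyl-6,7-dihydro-1H-isochromen-8(5H)-one
Conditions: Ph3PAuNTf2 (3 mol %), CH2Cl2, rt
Reagents that add atoms: none
Why: Gold-catalysed 6-endo-dig hydroalkoxylation (cycloisomerisation of a 2-alkynylbenzyl-alcohol-type substrate): monovalent gold activates the alkyne and the C1 hydroxyl adds to C3. C3 is the δ-carbon of the ynenone and carries the alkenyl group, so attack there should be preferred over 5-exo attack at C4; protodeauration gives the dienol ether.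

Step 13
Reactants: 17 (6R,7R)-3-[(E)-3-(tert-butyldiphenylsilyloxy)prop-1-enyl]-6,7-(isopropylidenedioxy)-7-methyl-6,7-dihydro-1H-isochromen-8(5H)-one
Product: 18 (6R,7R)-3-[(E)-3-(tert-butyldiphenylsilyloxy)prop-1-enyl]-6,7-dihydroxy-7-methyl-6,7-dihydro-1H-isochromen-8(5H)-one
Conditions: CF3CO2H/H2O (4:1), CH2Cl2, 0 °C
Reagents that add atoms: none
Why: Acid hydrolysis of the isopropylidene ketal. The push–pull dienol ether should survive because any hydration at C3 is reversible and recloses to the six-membered ring, and the primary tert-butyldiphenylsilyl ether withstands brief aqueous CF3CO2H.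

Step 14
Reactants: 19 orsellinic acid (2,4-dihydroxy-6-methylbenzoic acid)
Product: 20 tert-butyldimethylsilyl 2,4-bis(tert-butyldimethylsilyloxy)-6-methylbenzoate
Conditions: t-BuMe2SiCl (3.3 equiv), imidazole, DMF, rt
Reagents that add atoms: tert-butyl(chloro)dimethylsilane, CC(C)(C)[Si](C)(C)Cl
Why: Exhaustive silylation masks both phenols and gives a silyl ester that can be converted into the acid chloride under neutral conditions.

Step 15
Reactants: 18 (6R,7R)-3-[(E)-3-(tert-butyldiphenylsilyloxy)prop-1-enyl]-6,7-dihydroxy-7-methyl-6,7-dihydro-1H-isochromen-8(5H)-one; 20 tert-butyldimethylsilyl 2,4-bis(tert-butyldimethylsilyloxy)-6-methylbenzoate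
Product: 22 (6R,7R)-3-[(E)-3-(tert-butyldiphenylsilyloxy)prop-1-enyl]-7-hydroxy-7-methyl-8-oxo-5,6,7,8-tetrahydro-1H-isochromen-6-yl 2,4-bis(tert-butyldimethylsilyloxy)-6-methylbenzoate, via acid chloride 21 (not isolated)
Conditions: (COCl)2, DMF (cat.), CH2Cl2, 0 °C → rt, evaporate; then 18, DMAP, NEt3, CH2Cl2, 0 °C → rt
Reagents that add atoms: none
Why: Oxalyl chloride with catalytic DMF converts the silyl ester into acid chloride 21 without free hydrogen chloride, so the aryl silyl ethers stay. DMAP-catalysed acylation should then take the secondary C6 hydroxyl only, the tertiary C7 hydroxyl being too hindered; the C6–O bond is not broken, so C6 keeps its configuration.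

Step 16
Reactants: 22 (6R,7R)-3-[(E)-3-(tert-butyldiphenylsilyloxy)prop-1-enyl]-7-hydroxy-7-methyl-8-oxo-5,6,7,8-tetrahydro-1H-isochromen-6-yl 2,4-bis(tert-butyldimethylsilyloxy)-6-methylbenzoate
Product: 23 entonaemin A, (6R,7R)-7-hydroxy-3-[(E)-3-hydroxyprop-1-enyl]-7-methyl-8-oxo-5,6,7,8-tetrahydro-1H-isochromen-6-yl 2,4-dihydroxy-6-methylbenzoate
Conditions: HF·pyridine, pyridine, THF, 0 °C → rt
Reagents that add atoms: none
Why: Fluoride-mediated desilylation should remove the two aryl silyl ethers and the primary silyl ether in one operation. The pyridine-buffered reagent is neither basic enough to start β-elimination of the orsellinate nor acidic enough to hydrolyse the dienol ether.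

Compound list

1 | 2-C-methyl-D-erythrono-1,4-lactone, (3R,4R)-3,4-dihydroxy-3-methyloxolan-2-one | O[C@@H]1COC(=O)[C@]1(C)O | starting material
2 | 2,3-O-isopropylidene-2-C-methyl-D-erythrono-1,4-lactone, (3aR,6aR)-2,2,3a-trimethyldihydrofuro[3,4-d][1,3]dioxol-4(3aH)-one | CC1(C)O[C@@H]2COC(=O)[C@]2(C)O1 | intermediate
3 | potassium (2R,3R)-4-hydroxy-2,3-(isopropylidenedioxy)-2-methylbutanoate | [K+].[O-]C(=O)[C@]1(C)OC(C)(C)O[C@@H]1CO | intermediate (not isolated)
4 | methyl (2R,3R)-4-hydroxy-2,3-(isopropylidenedioxy)-2-methylbutanoate | COC(=O)[C@]1(C)OC(C)(C)O[C@@H]1CO | intermediate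
5 | methyl (2R,3R)-2,3-(isopropylidenedioxy)-2-methyl-4-(trifluoromethylsulfonyloxy)butanoate | COC(=O)[C@]1(C)OC(C)(C)O[C@@H]1COS(=O)(=O)C(F)(F)F | intermediate
6 | methyl (2R,3R)-2,3-(isopropylidenedioxy)-2,5-dimethylhex-5-enoate | COC(=O)[C@]1(C)OC(C)(C)O[C@@H]1CC(C)=C | intermediate
7 | methyl (2R,3R)-2,3-(isopropylidenedioxy)-2-methyl-5-oxohexanoate | COC(=O)[C@]1(C)OC(C)(C)O[C@@H]1CC(C)=O | intermediate (precursor of the key step)
8 | lithium enolate of 7 at the methyl group, methyl (2R,3R)-2,3-(isopropylidenedioxy)-5-(lithiooxy)-2-methylhex-5-enoate | COC(=O)[C@]1(C)OC(C)(C)O[C@@H]1CC(=C)O[Li] | intermediate (not isolated)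
9 | (3aR,7aR)-2,2,3a-trimethyltetrahydro-1,3-benzodioxole-4,6-dione (ring A 1,3-dione, carbonyls at C8 and C4a, ketal on the C6 and C7 oxygens) | O=C1CC(=O)[C@]2(C)OC(C)(C)O[C@@H]2C1 | intermediate (product of the key step)
10 | (3aR,7aR)-5-[(dimethylamino)methylidene]-2,2,3a-trimethyltetrahydro-1,3-benzodioxole-4,6-dione | O=C1C(=CN(C)C)C(=O)[C@]2(C)OC(C)(C)O[C@@H]2C1 | intermediate
11 | N-{[(3aR,7aR)-6-chloro-2,2,3a-trimethyl-4-oxo-3a,4,7,7a-tetrahydro-1,3-benzodioxol-5-yl]methylidene}-N-methylmethanaminium chloride | ClC1=C(C=[N+](C)C)C(=O)[C@]2(C)OC(C)(C)O[C@@H]2C1.[Cl-] | intermediate (not isolated)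
12 | (3aR,7aR)-6-chloro-2,2,3a-trimethyl-4-oxo-3a,4,7,7a-tetrahydro-1,3-benzodioxole-5-carbaldehyde (Cl on C4a, CHO on C8a) | ClC1=C(C=O)C(=O)[C@]2(C)OC(C)(C)O[C@@H]2C1 | intermediate
13 | (E)-pent-2-en-4-yn-1-ol | C#C/C=C/CO | starting material
14 | (E)-tert-butyl(pent-2-en-4-ynyloxy)diphenylsilane | C#C/C=C/CO[Si](c1ccccc1)(c1ccccc1)C(C)(C)C | intermediate
15 | (3aR,7aR)-6-[(E)-5-(tert-butyldiphenylsilyloxy)pent-3-en-1-ynyl]-2,2,3a-trimethyl-4-oxo-3a,4,7,7a-tetrahydro-1,3-benzodioxole-5-carbaldehyde | CC(C)(C)[Si](c1ccccc1)(c1ccccc1)OC/C=C/C#CC1=C(C=O)C(=O)[C@]2(C)OC(C)(C)O[C@@H]2C1 | intermediate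
16 | (3aR,7aR)-6-[(E)-5-(tert-butyldiphenylsilyloxy)pent-3-en-1-ynyl]-5-(hydroxymethyl)-2,2,3a-trimethyl-7,7a-dihydro-1,3-benzodioxol-4(3aH)-one | CC(C)(C)[Si](c1ccccc1)(c1ccccc1)OC/C=C/C#CC1=C(CO)C(=O)[C@]2(C)OC(C)(C)O[C@@H]2C1 | intermediate
17 | (6R,7R)-3-[(E)-3-(tert-butyldiphenylsilyloxy)prop-1-enyl]-6,7-(isopropylidenedioxy)-7-methyl-6,7-dihydro-1H-isochromen-8(5H)-one | CC1(C)O[C@@H]2CC3=C(COC(/C=C/CO[Si](c4ccccc4)(c4ccccc4)C(C)(C)C)=C3)C(=O)[C@]2(C)O1 | intermediate
18 | (6R,7R)-3-[(E)-3-(tert-butyldiphenylsilyloxy)prop-1-enyl]-6,7-dihydroxy-7-methyl-6,7-dihydro-1H-isochromen-8(5H)-one | O[C@@H]1CC2=C(COC(/C=C/CO[Si](c3ccccc3)(c3ccccc3)C(C)(C)C)=C2)C(=O)[C@]1(C)O | intermediate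
19 | orsellinic acid, 2,4-dihydroxy-6-methylbenzoic acid | Cc1cc(O)cc(O)c1C(O)=O | starting material
20 | tert-butyldimethylsilyl 2,4-bis(tert-butyldimethylsilyloxy)-6-methylbenzoate | Cc1cc(O[Si](C)(C)C(C)(C)C)cc(O[Si](C)(C)C(C)(C)C)c1C(=O)O[Si](C)(C)C(C)(C)C | intermediate
21 | 2,4-bis(tert-butyldimethylsilyloxy)-6-methylbenzoyl chloride | Cc1cc(O[Si](C)(C)C(C)(C)C)cc(O[Si](C)(C)C(C)(C)C)c1C(Cl)=O | intermediate (not isolated)
22 | (6R,7R)-3-[(E)-3-(tert-butyldiphenylsilyloxy)prop-1-enyl]-7-hydroxy-7-methyl-8-oxo-5,6,7,8-tetrahydro-1H-isochromen-6-yl 2,4-bis(tert-butyldimethylsilyloxy)-6-methylbenzoate | Cc1cc(O[Si](C)(C)C(C)(C)C)cc(O[Si](C)(C)C(C)(C)C)c1C(=O)O[C@@H]1CC2=C(COC(/C=C/CO[Si](c3ccccc3)(c3ccccc3)C(C)(C)C)=C2)C(=O)[C@]1(C)O | intermediate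
23 | entonaemin A, (6R,7R)-7-hydroxy-3-[(E)-3-hydroxyprop-1-enyl]-7-methyl-8-oxo-5,6,7,8-tetrahydro-1H-isochromen-6-yl 2,4-dihydroxy-6-methylbenzoate | Cc1cc(O)cc(O)c1C(=O)O[C@@H]1CC2=C(COC(/C=C/CO)=C2)C(=O)[C@]1(C)O | target

Total step count: 16. Longest linear sequence: 14 steps from lactone 1 (steps 1 to 8, 10 to 13, 15 and 16); steps 9 and 14 prepare the two side fragments.

Steps least certain to work

Step 6 (key step). Enolisation may go in part toward C5, followed by expulsion of the C6 ketal oxygen; or attack on the hindered, α-oxygenated ester may be so slow that intermolecular aldol reactions of 7 take over. Fallback: the acceptor is changed from an ester to an aldehyde, which reacts under near-neutral enamine catalysis. Setting out from alkene 6, the ester is reduced with iBu2AlH at −78 °C to (2R,3R)-2,3-(isopropylidenedioxy)-2,5-dimethylhex-5-enal F1. Ozonolysis gives the keto aldehyde (2R,3R)-2,3-(isopropylidenedioxy)-2-methyl-5-oxohexanal F2, which has no enolisable aldehyde position. A proline-mediated intramolecular aldol addition then forms the C8–C8a bond and gives the β-hydroxy ketone F3 (9 with CH(OH) at C8, either epimer), and Dess–Martin oxidation leads back into the route at dione 9.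

Step 2. The cis-dioxolane holds the C5 oxygen next to the ester carbon, so 4 may close back to lactone 2 during methylation or work-up, and triflate 5 may do the same by attack of the ester carbonyl oxygen. Fallback: the carboxyl carbon is carried as a vinyl group, which cannot lactonise. Setting out from 2, reduction with iBu2AlH gives the lactol 2,3-O-isopropylidene-2-C-methyl-D-erythrofuranose F4, and Wittig methylenation with Ph3P=CH2 gives the alkenol [(4R,5S)-5-ethenyl-2,2,5-trimethyl-1,3-dioxolan-4-yl]methanol F5. Its triflate F6 is coupled with the cuprate of step 4 to the diene F7 (the 2-methylprop-2-enyl analogue of F5). Ozonolysis of both double bonds gives keto aldehyde F2, Pinnick oxidation with NaClO2 gives (2R,3R)-2,3-(isopropylidenedioxy)-2-methyl-5-oxohexanoic acid F8, and Me3SiCHN2 returns to the route at keto ester 7.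

Step 8. Activation may take place at the C8 oxygen, chloride may attack the aminomethylene carbon, or traces of hydrogen chloride may open the ketal. Fallback: the alkyne is brought in by carbonyl addition, which replaces steps 8 and 10 and needs neither a C–Cl bond nor palladium. Setting out from enaminone 10 and enyne 14, deprotonation of 14 with n-BuLi gives the lithium acetylide F9, which should add 1,2 to the less hindered C4a carbonyl of the vinylogous amide to give the carbinol F10. Dilute aqueous HCl in THF at 0 °C then removes water with the help of the enamine nitrogen and hydrolyses the iminium ion (a Stork–Danheiser-type transposition), which comes back to the route at aldehyde 15.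

Step 13. The ring-fused ketal beside the ketone may need acid strong enough to open ring B irreversibly or to cleave the C11 silyl ether. Fallback: the diol protection is changed while the compound is still the robust dione. Setting out from 9, aqueous CF3CO2H gives the dihydroxy dione F11, and Et3SiOTf with 2,6-lutidine gives the bis(triethylsilyl) ether F12 (the silyl enol ether of the dione falls off on work-up). Steps 7, 8, 10, 11 and 12 are then run in this series through enaminone F13, chloro aldehyde F14, enynyl aldehyde F15, alcohol F16 and pyran F17. HF·pyridine in pyridine at 0 °C removes the two triethylsilyl ethers before the primary tert-butyldiphenylsilyl ether and returns to the route at diol 18.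

Step 15. The 2,6-disubstituted acid chloride may fail to reach the secondary hydroxyl beside the quaternary C7, and forcing the acylation with more base or heat invites β-elimination at C5/C6. Fallback: the arene is built on the oxygen instead of being attached to it. Setting out from diol 18, heating with the diketo-dioxinone A6 in toluene unmasks an unhindered ketene carbon that the C6 hydroxyl captures to give the triketo ester F18. NEt3 followed by mild acid closes and aromatises the chain to 11-O-(tert-butyldiphenylsilyl) entonaemin A F19, and HF·pyridine as in step 16 returns to the route at target 23.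

Further compounds

F1 | step 6 | (2R,3R)-2,3-(isopropylidenedioxy)-2,5-dimethylhex-5-enal | O=C[C@]1(C)OC(C)(C)O[C@@H]1CC(C)=C
F2 | step 6 | (2R,3R)-2,3-(isopropylidenedioxy)-2-methyl-5-oxohexanal | O=C[C@]1(C)OC(C)(C)O[C@@H]1CC(C)=O
F3 | step 6 | 4-hydroxy-2,2,3a-trimethylhexahydro-1,3-benzodioxol-6-one (9 with CH(OH) at C8, C6 and C7 as in 9, either C8 epimer) | O=C1CC(O)[C@]2(C)OC(C)(C)O[C@@H]2C1
F4 | step 2 | 2,3-O-isopropylidene-2-C-methyl-D-erythrofuranose (lactol of 2, both anomers) | CC1(C)O[C@@H]2COC(O)[C@]2(C)O1
F5 | step 2 | [(4R,5S)-5-ethenyl-2,2,5-trimethyl-1,3-dioxolan-4-yl]methanol | C=C[C@]1(C)OC(C)(C)O[C@@H]1CO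
F6 | step 2 | trifluoromethanesulfonate of F5 | C=C[C@]1(C)OC(C)(C)O[C@@H]1COS(=O)(=O)C(F)(F)F
F7 | step 2 | 4-ethenyl-2,2,4-trimethyl-5-(2-methylprop-2-enyl)-1,3-dioxolane, configuration as in F5 | C=C[C@]1(C)OC(C)(C)O[C@@H]1CC(C)=C
F8 | step 2 | (2R,3R)-2,3-(isopropylidenedioxy)-2-methyl-5-oxohexanoic acid | OC(=O)[C@]1(C)OC(C)(C)O[C@@H]1CC(C)=O
F9 | step 8 | lithium (E)-5-(tert-butyldiphenylsilyloxy)pent-3-en-1-ynide | [Li]C#C/C=C/CO[Si](c1ccccc1)(c1ccccc1)C(C)(C)C
F10 | step 8 | 1,2-adduct of F9 at the C4a carbonyl of 10 (tertiary propargylic carbinol, either C4a epimer) | CN(C)C=C1C(=O)[C@]2(C)OC(C)(C)O[C@@H]2CC1(O)C#C/C=C/CO[Si](c1ccccc1)(c1ccccc1)C(C)(C)C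
F11 | step 13 | (4R,5R)-4,5-dihydroxy-4-methylcyclohexane-1,3-dione | O[C@@H]1CC(=O)CC(=O)[C@]1(C)O
F12 | step 13 | (4R,5R)-4-methyl-4,5-bis(triethylsilyloxy)cyclohexane-1,3-dione | CC[Si](CC)(CC)O[C@@H]1CC(=O)CC(=O)[C@]1(C)O[Si](CC)(CC)CC
F13 | step 13 | 2-[(dimethylamino)methylidene] derivative of F12 | CC[Si](CC)(CC)O[C@@H]1CC(=O)C(=CN(C)C)C(=O)[C@]1(C)O[Si](CC)(CC)CC
F14 | step 13 | bis(triethylsilyl) analogue of 12 (Cl on C4a, CHO on C8a) | CC[Si](CC)(CC)O[C@@H]1CC(Cl)=C(C=O)C(=O)[C@]1(C)O[Si](CC)(CC)CC
F15 | step 13 | bis(triethylsilyl) analogue of 15 | CC[Si](CC)(CC)O[C@@H]1CC(C#C/C=C/CO[Si](c2ccccc2)(c2ccccc2)C(C)(C)C)=C(C=O)C(=O)[C@]1(C)O[Si](CC)(CC)CC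
F16 | step 13 | bis(triethylsilyl) analogue of 16 | CC[Si](CC)(CC)O[C@@H]1CC(C#C/C=C/CO[Si](c2ccccc2)(c2ccccc2)C(C)(C)C)=C(CO)C(=O)[C@]1(C)O[Si](CC)(CC)CC
F17 | step 13 | 6,7-bis(triethylsilyl) ether of 18 | CC[Si](CC)(CC)O[C@@H]1CC2=C(COC(/C=C/CO[Si](c3ccccc3)(c3ccccc3)C(C)(C)C)=C2)C(=O)[C@]1(C)O[Si](CC)(CC)CC
F18 | step 15 | 3,5,7-trioxooctanoate of 18 at the C6 oxygen | CC(=O)CC(=O)CC(=O)CC(=O)O[C@@H]1CC2=C(COC(/C=C/CO[Si](c3ccccc3)(c3ccccc3)C(C)(C)C)=C2)C(=O)[C@]1(C)O
F19 | step 15 | 11-O-(tert-butyldiphenylsilyl) entonaemin A | Cc1cc(O)cc(O)c1C(=O)O[C@@H]1CC2=C(COC(/C=C/CO[Si](c3ccccc3)(c3ccccc3)C(C)(C)C)=C2)C(=O)[C@]1(C)O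
A1 | alternative 1 | open-chain (Z)-vinyl iodide with vinyl ketone, C7 carbinol and silylated orsellinate at C6 | C=CC(=O)[C@](C)(O)[C@H](OC(=O)c1c(C)cc(O[Si](C)(C)C(C)(C)C)cc1O[Si](C)(C)C(C)(C)C)C/C(I)=C/C(=O)/C=C/CO[Si](C)(C)C(C)(C)C
A2 | alternative 1 | tris(tert-butyldimethylsilyl) entonaemin A | Cc1cc(O[Si](C)(C)C(C)(C)C)cc(O[Si](C)(C)C(C)(C)C)c1C(=O)O[C@@H]1CC2=C(COC(/C=C/CO[Si](C)(C)C(C)(C)C)=C2)C(=O)[C@]1(C)O
A3 | alternative 2 | 1-acetylcyclopent-2-en-1-ol with the C8 hydroxyl cis to the C6 ester, carrying the enyne and silyloxymethyl arms | CC(=O)[C@]1(O)C(CO[Si](C)(C)C(C)(C)C)=C(C#C/C=C/CO[Si](C)(C)C(C)(C)C)C[C@H]1OC(=O)c1c(C)cc(O[Si](C)(C)C(C)(C)C)cc1O[Si](C)(C)C(C)(C)C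
A4 | alternative 2 | cyclohexenone α-ketol (ring A) with the silylated orsellinate at C6, the free C7 carbinol, the silylated enyne at C4a and the silyloxymethyl group at C8a | Cc1cc(O[Si](C)(C)C(C)(C)C)cc(O[Si](C)(C)C(C)(C)C)c1C(=O)O[C@@H]1CC(C#C/C=C/CO[Si](C)(C)C(C)(C)C)=C(CO[Si](C)(C)C(C)(C)C)C(=O)[C@]1(C)O
A5 | alternative 3 | (6R,7R)-3-[(E)-3-(tert-butyldimethylsilyloxy)prop-1-enyl]-6,7-dihydroxy-7-methyl-6,7-dihydro-1H-isochromen-8(5H)-one | O[C@@H]1CC2=C(COC(/C=C/CO[Si](C)(C)C(C)(C)C)=C2)C(=O)[C@]1(C)O
A6 | alternative 3 | 2,2-dimethyl-6-(2,4-dioxopentyl)-4H-1,3-dioxin-4-one | CC(=O)CC(=O)CC1=CC(=O)OC(C)(C)O1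
A7 | alternative 3 | 11-O-(tert-butyldimethylsilyl) entonaemin A | Cc1cc(O)cc(O)c1C(=O)O[C@@H]1CC2=C(COC(/C=C/CO[Si](C)(C)C(C)(C)C)=C2)C(=O)[C@]1(C)O
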